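The ratio of two logarithms measures how a single-handed catalyst sorts a racemate. With f the fraction of each substrate left of its own charge, the apparent selectivity factor A = ln f(left-handed) / ln f(right-handed) stands at 1 for no sorting, the symmetric zero of the scale.

all flasks: left-handed substrate 0.050 M; right-handed substrate 0.050 M; precatalyst 5 mol%
- delta: coupling partner 2 equiv; free catalyst 26 mol%; run made earlier
- blue: coupling partner 2.00 equiv; free catalyst 20 mol%; time 1.5 h
- green: coupling partner 2.00 equiv; free catalyst 30 mol%; time 1.5 h

delta run (percent of the left-handed substrate and right-handed substrate together charged)

| time / min | right-handed substrate / % | left-handed substrate / % |
|---|---|---|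
| 4.00 | 48.3 | 45.5 |
| 8.00 | 47.1 | 41.7 |
| 20.0 | 43.1 | 34.1 |
| 50.0 | 34.0 | 22.7 |

(each reading ± 0.3 percentage points)

- free catalyst is single-handed; left-handed substrate and right-handed substrate are mirror images of each other, charged as a racemate, each of them at the stated concentration
- on the list of suspects stand: coupling partner + free catalyst + left-handed substrate -> free catalyst + left-handed product; coupling partner + free catalyst + right-handed substrate -> free catalyst + right-handed product; left-handed substrate + racemization catalyst <-> right-handed substrate + racemization catalyst; precatalyst -> racemization catalyst; 2 racemization catalyst -> spent catalyst B; racemization catalyst -> spent catalyst A
- an excess is the difference of the two amounts in percent of their sum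
- an excess is below zero if the other one leads

- which one finishes higher in excess of right-handed substrate over left-handed substrate among what is left of the two ("neither" within 2 percentage points) (blue / green / neither)
- excess of right-handed substrate over left-handed substrate among what is left of the two at the end, blue
- excess of right-handed substrate over left-handed substrate among what is left of the two at the end, green

In delta, A reads 2.73 at 4.00 min, with a large share of scatter on so small a loss. We carry the apparent selectivity factor at its last reading, 2.05, which is lower than the first.

The coupling partner is charged equal to both substrates together and goes one for one, so x, the substrate fraction left, equals its fraction too. We take the inverse of x, minus one, as growing in proportion to time and free catalyst, from 0.764 at the last reading of delta. That gives x = 48.6% for blue and 38.7% for green.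

Holding A at two makes the left-handed fraction the square of the right-handed fraction f, whose sum with f is twice x. The excess is then one minus f over one plus f: we reckon 24.6% for blue and 32.3% for green, so we pick green, by 7.7 percentage points against a margin of 2 points.

The forecast says green, with 21.5% (17.5% to 26%) for blue and 27% (22.5% to 32%) for green, because “its resolution drive is stronger against the same racemization”. Our two figures are higher than the two of the forecast.

The flask gives green: 23.1% for blue, 29.3% for green.

    coupling partner + free catalyst + left-handed substrate → free catalyst + left-handed product (k = 19.6 M⁻² min⁻¹)
    coupling partner + free catalyst + right-handed substrate → free catalyst + right-handed product (k = 5.33 M⁻² min⁻¹)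
    left-handed substrate + racemization catalyst ⇌ right-handed substrate + racemization catalyst, rate k3*[racemization catalyst]*[left-handed substrate] forward; the back reaction follows from the equilibrium constant (k = 11.0 M⁻¹ min⁻¹)
    precatalyst → racemization catalyst (k = 0.473 min⁻¹)
    2 racemization catalyst → spent catalyst B (k = 8.66 M⁻¹ min⁻¹)
    racemization catalyst → spent catalyst A (k = 0.00689 min⁻¹)

In blue, coupling of left-handed substrate turned over 37.7% of the substrates charged, while racemization ran a net 6.67% from right-handed back to left-handed. What remained in blue gives A = 1.94, and in the neighbour of green with 5.00 equiv of coupling partner, whose excess is 70.0%, A is 1.98.

The data come from a simulation on assumed constants, noise included.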